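| flask | starting material | second substrate | partner | free catalyst | impurity | remark |
|---|---|---|---|---|---|---|
| cedar | 0.050 M | 0.050 M | 0.075 M | 4.5 mM | 2.1 mM | run made earlier |
| birch | 0.050 M | 0.050 M | 0.075 M | 4.5 mM | 4.7 mM | run made earlier |
| ash | 0.10 M | 0.050 M | 0.075 M | 4.5 mM | 3.1 mM | run made earlier |
| flask | 0.050 M | 0.0500 M | 0.0750 M | 4.5 mM | 3.1 mM |  |

| run | time / min | target / % | starting material / % |
|---|---|---|---|
| cedar | 0.500 | 3.9 | 93.9 |
| cedar | 0.833 | 7.8 | 91.6 |
| cedar | 1.33 | 11.9 | 87.0 |
| cedar | 2.00 | 15.9 | 82.0 |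
| cedar | 4.00 | 29.5 | 68.8 |
| cedar | 6.00 | 39.5 | 60.0 |
| birch | 0.500 | 0.4 | 99.0 |
| birch | 0.833 | 1.6 | 98.0 |
| birch | 1.33 | 1.3 | 98.1 |
| birch | 2.00 | 1.7 | 97.7 |
| birch | 4.00 | 2.0 | 98.4 |
| birch | 6.00 | 2.3 | 97.7 |
| ash | 1.33 | 6.5 | 93.5 |
| ash | 2.50 | 10.6 | 88.9 |
| ash | 4.00 | 15.3 | 83.6 |
| ash | 5.00 | 19.7 | 80.8 |
| ash | 6.00 | 21.6 | 78.5 |

(scatter of a reading: 0.5 percentage points)

- no earlier run changes the charge of partner; that part of a forecast is a guess

1. The slowness of the birch run stands out: target reaches 2.3% at 6.00 min, against 39.5% in the cedar run. Impurity charged in birch, 4.7 mM, is more than the free catalyst charged, 4.5 mM.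

2. Two amounts are therefore compared, c(free catalyst) and c(impurity), both as charged, reading the impurity as a catalyst poison taken one for one. In the flask this gives 1.40 mM: the live catalyst, catalyst charged less impurity charged. In cedar it gives 2.40 mM.

3. Cedar passes 20% conversion between 2.00 min and 4.00 min, where its target readings climb at 3.40 mM min⁻¹. That reading is 1.42 min⁻¹ per live catalyst. The flask has cedar's charges apart from the impurity, so this reckoning puts its rate at that conversion near 1.99 mM min⁻¹.

* apparent order in partner when 20% of the starting material are converted (percent change of the rate of making target for one percent more partner charged)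

4. No run changes the partner, so this reckoning yields no order in partner. The forecast says 0.4, holding that “a fractional order is a reasonable guess”.

5. The flask gives 1.2, above the forecast.

    starting material + free catalyst ⇌ catalyst intermediate A (K = 18.0 M⁻¹, k = 4.80 M⁻¹ s⁻¹)
    free catalyst + impurity → spent catalyst (k = 270 M⁻¹ s⁻¹)
    partner + catalyst intermediate B → free catalyst + second product (k = 0.790 M⁻¹ s⁻¹)
    second substrate + free catalyst ⇌ catalyst intermediate B (K = 39.0 M⁻¹, k = 3.40 M⁻¹ s⁻¹)
    partner + catalyst intermediate A → free catalyst + target (k = 2.10 M⁻¹ s⁻¹)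

6. At 2.12 min in the flask, catalyst intermediate A falls back 1.9 times faster than it goes on with the partner. The flask's rate of making target at 4.06 min, 1.96 mM min⁻¹, divided by its live catalyst, is 1.40 min⁻¹, against the 1.42 min⁻¹ read from cedar.

(All runs were generated by integration with made-up constants; the scatter is artificial.)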